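**Assumption:** ethyl (S)-lactate, 5-bromo-1,2,3-trimethoxybenzene, TBSCl, propionyl chloride and Ph3P=CHCO2Et are commercial. The minor Z-enoate from the Wittig step is removed by chromatography.

## Retrosynthetic overview
1. Peperomin C (**1**) comes from alkenyl acid **2** by ozonolysis of the propenyl group, NaBH4 reduction and lactonization. The lactone ring is the only ring formed after the skeleton is built, and both aryl rings are carried in from commercial bromide **7**.
2. Acid **2** comes from Claisen acid **3**. The CO2Et group of **3** becomes the Ar2CH group by double ArMgBr addition and ionic deoxygenation, with the carboxylate protecting the acid.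
3. Key step: an Ireland–Claisen [3,3] rearrangement of propionate **4** forms the C3–C4 bond and both stereocenters, with chirality transferred from the carbinol carbon of **4**.
4. **4** comes from (S)-allylic alcohol **5**, which comes from ethyl (S)-lactate **6** by silylation, DIBAL/Wittig and desilylation.

## Route

**Step 1**
Reactants: **6** ethyl (S)-lactate; **8** tert-butyldimethylsilyl chloride
Product: **9** ethyl (S)-2-(TBSO)propanoate
Conditions: TBSCl, imidazole, DMF, 0 °C → rt
Reagents that add atoms: TBSCl, CC(C)(C)[Si](C)(C)Cl
Why: Silyl protection of the secondary alcohol (Corey silylation) leaves the stereocenter untouched and prevents O–H interference in the DIBAL/Wittig step.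

**Step 2**
Reactants: **9**; **10** ethyl (triphenylphosphoranylidene)acetate
Product: **11** ethyl (2E,4S)-4-(TBSO)pent-2-enoate
Conditions: DIBAL-H (1.05 equiv), CH2Cl2, –78 °C; then **10** (1.5 equiv), –78 °C → rt
Reagents that add atoms: Ph3P=CHCO2Et, CCOC(=O)C=P(c1ccccc1)(c1ccccc1)c1ccccc1
Why: DIBAL stops at the aluminium hemiacetal stage, which masks the racemization-prone α-silyloxy aldehyde. Wittig olefination of this intermediate with a stabilized ylide gives the E-enoate, and the carbinol center is not touched.

**Step 3**
Reactants: **11**
Product: **5** ethyl (2E,4S)-4-hydroxypent-2-enoate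
Conditions: HF·pyridine, pyridine/THF, 0 °C → rt
Reagents that add atoms: none
Why: Fluoride-mediated Si–O cleavage frees the allylic alcohol under mildly acidic conditions, so the enoate is not isomerized or eliminated.

**Step 4**
Reactants: **5**; **12** propionyl chloride
Product: **4** ethyl (2E,4S)-4-(propanoyloxy)pent-2-enoate
Conditions: EtCOCl, pyridine, DMAP (cat.), CH2Cl2, 0 °C
Reagents that add atoms: propionyl chloride, CCC(=O)Cl
Why: Ordinary Schotten–Baumann-type acylation gives the allylic propionate needed for the Claisen rearrangement, with no stereochemical change.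

**Step 5 (key step)**
Reactants: **4**
Product: **3** (2S,3R,4E)-3-(ethoxycarbonyl)-2-methylhex-4-enoic acid
Conditions: LDA (1.3 equiv) added to **4** and TMSCl (2 equiv) in THF/DMPU (4:1), –78 °C → rt, 12 h; then 1 M HCl
Reagents that add atoms: none (the TMS ester is cleaved on work-up)
Why: Ireland–Claisen [3,3] rearrangement. In DMPU-containing THF the ester gives the silyl ketene acetal with the methyl trans to the allyl oxygen. The chair transition state places the E-alkene CO2Et and the carbinol methyl pseudo-equatorial, giving the 2,3-syn acid, which becomes the trans-lactone. The (S) carbinol centre fixes the absolute configuration at both new centers, (2S,3R) in this numbering, which corresponds to (3S,4S) in the lactone.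

**Step 6**
Reactants: **3**; **7** 5-bromo-1,2,3-trimethoxybenzene, converted in situ to 3,4,5-trimethoxyphenylmagnesium bromide
Product: **13** (2S,3R,4E)-3-[hydroxybis(3,4,5-trimethoxyphenyl)methyl]-2-methylhex-4-enoic acid
Conditions: **7** (5 equiv) + Mg, THF, reflux 1 h; add **3**, 0 °C → rt, 6 h; aq. NH4Cl, then citric acid to pH 4
Reagents that add atoms: 3,4,5-trimethoxyphenylmagnesium bromide, COc1cc([Mg]Br)cc(OC)c1OC
Why: The first equivalent of ArMgBr converts the acid into a magnesium carboxylate, which resists addition. The ethyl ester then takes up two aryl groups (Grignard double addition) to give the tertiary diarylcarbinol. Some of this product may close to the 5,5-diaryl lactone on work-up, and step 7 converges both forms.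

**Step 7**
Reactants: **13**
Product: **2** (2S,3S,4E)-3-[bis(3,4,5-trimethoxyphenyl)methyl]-2-methylhex-4-enoic acid
Conditions: Et3SiH (5 equiv), TFA, CH2Cl2, 0 °C → rt, 2 h
Reagents that add atoms: none (only hydride is delivered)
Why: Ionic hydrogenation through the 4-OMe-stabilized diaryl carbocation delivers hydride to give the Ar2CH group. Any diaryl lactone present re-ionizes at the benzylic C–O bond and is reduced to the same acid. The adjacent stereocenters are not involved.

**Step 8**
Reactants: **2**
Product: **1** peperomin C, (3S,4S)-4-[bis(3,4,5-trimethoxyphenyl)methyl]-3-methyldihydrofuran-2(3H)-one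
Conditions: O3 (about 1 equiv), CH2Cl2/MeOH 4:1, –78 °C; then NaBH4, –78 → 0 °C; then 1 M HCl, rt (cat. TsOH if needed)
Reagents that add atoms: ozone, O=[O+][O-] (its oxygen becomes the ring oxygen)
Why: Ozonolysis cleaves the disubstituted propenyl alkene selectively at –78 °C with controlled ozone, and NaBH4 reduces the resulting C5 aldehyde to the primary alcohol. The γ-hydroxy acid then lactonizes on acidification. C3 is a carboxylate α-carbon and is untouched, and the trans-lactone is thermodynamically favoured at C4.

## Compound list
1 | peperomin C, (3S,4S)-4-[bis(3,4,5-trimethoxyphenyl)methyl]-3-methyldihydrofuran-2(3H)-one | COc1cc(C(c2cc(OC)c(OC)c(OC)c2)[C@@H]2COC(=O)[C@H]2C)cc(OC)c1OC | target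
2 | (2S,3S,4E)-3-[bis(3,4,5-trimethoxyphenyl)methyl]-2-methylhex-4-enoic acid | OC(=O)[C@@H](C)[C@H](C(c1cc(OC)c(OC)c(OC)c1)c1cc(OC)c(OC)c(OC)c1)/C=C/C | intermediate
3 | (2S,3R,4E)-3-(ethoxycarbonyl)-2-methylhex-4-enoic acid | OC(=O)[C@@H](C)[C@H](C(=O)OCC)/C=C/C | intermediate
4 | ethyl (2E,4S)-4-(propanoyloxy)pent-2-enoate | C[C@H](OC(=O)CC)/C=C/C(=O)OCC | intermediate
5 | ethyl (2E,4S)-4-hydroxypent-2-enoate | C[C@H](O)/C=C/C(=O)OCC | intermediate
6 | ethyl (S)-lactate | C[C@H](O)C(=O)OCC | starting material
7 | 5-bromo-1,2,3-trimethoxybenzene | COc1cc(Br)cc(OC)c1OC | starting material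
8 | tert-butyldimethylsilyl chloride | CC(C)(C)[Si](C)(C)Cl | starting material
9 | ethyl (S)-2-(TBSO)propanoate | C[C@H](O[Si](C)(C)C(C)(C)C)C(=O)OCC | intermediate
10 | ethyl (triphenylphosphoranylidene)acetate | CCOC(=O)C=P(c1ccccc1)(c1ccccc1)c1ccccc1 | starting material
11 | ethyl (2E,4S)-4-(TBSO)pent-2-enoate | C[C@H](O[Si](C)(C)C(C)(C)C)/C=C/C(=O)OCC | intermediate
12 | propionyl chloride | CCC(=O)Cl | starting material
13 | (2S,3R,4E)-3-[hydroxybis(3,4,5-trimethoxyphenyl)methyl]-2-methylhex-4-enoic acid | OC(=O)[C@@H](C)[C@H](C(O)(c1cc(OC)c(OC)c(OC)c1)c1cc(OC)c(OC)c(OC)c1)/C=C/C | intermediate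

**Total steps:** 8. **Longest linear sequence:** 8 (from ethyl (S)-lactate **6**).

## Three steps most likely to fail
1. **Step 5, Ireland–Claisen of the γ-acyloxy enoate.** The enoate γ-C–H can compete with propionate α-deprotonation, and the syn selectivity may be modest.
   Fallback: switch to an Eschenmoser–Claisen of **5** with N,N-dimethylpropionamide dimethyl acetal in refluxing xylene, which gives the dimethylamide in place of the acid. The amide survives ArMgBr, lactonizes under TsOH/toluene after the oxidative step, and any C3 epimer is equilibrated to the trans-lactone with base.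
2. **Step 6, chemoselective double ArMgBr addition.** The carboxylate may be attacked, C4 may epimerize, or the carbinol may cyclize prematurely.
   Fallback: first convert **3** into the lactone-ester by ozonolysis/NaBH4. Reduce the ester to the aldehyde, add ArMgBr to give the secondary benzylic alcohol, convert it to the carbonate, and install the second aryl group by Pd-catalysed Suzuki coupling with 3,4,5-trimethoxyphenylboronic acid.
3. **Step 8, ozonolysis in the presence of two electron-rich arenes.** Over-oxidation of the arenes, or C4 epimerization at the aldehyde stage, would lower the yield.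
   Fallback: replace ozone with OsO4 (cat.)/NaIO4 and 2,6-lutidine (Lemieux–Johnson cleavage), then reduce with NaBH4 and lactonize with acid.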